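**Plan**

- Locants: ring A is C1 (acyloxy CH), C2 (CHOH), C3 (methyl-bearing oxirane C), C4 (oxirane CH), C5 (CH2), C6 (CH carrying the chain); the chain is C7(=C14H2)–C8(O-angeloyl)–C9H2–C10/C11 oxirane.
- Enabling feature: the oxygens on C1 and C4 are 1,4-related across ring A and lie on the same face as the C6 chain, the C2 hydroxyl and the oxirane. C1 and C4 are therefore the bridgeheads of a 2-exo-substituted 7-oxanorbornane, and the methyl group on C3 marks it as a 3-methylfuran adduct.
- Retrosynthetic cuts, in order: both ester C–O bonds (O8–angeloyl, O1–2-methylbutanoyl); both oxiranes (C10/C11, then C3/C4); C2–H (back to the enone); the C4–O bond is re-formed to restore the bridge; C7–C8 (alkenyl triflate plus 4-methylpent-3-enal); finally C1–C6 and C4–C5 (furan plus acrylate).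
- Forward order: the [4+2] addition closes ring A together with its oxygen bridge; resolution; hydroboration puts oxygen on C2; the chain is built on the intact bicycle (ester, methyl ketone, enol triflate, C7–C8 coupling, C8 ketone, (8S) alcohol, angelate); the bridge is then broken at C4–O, O1 is acylated, C2 is reduced and the two oxiranes are added.
- Stereochemistry: C1 and C6 come from the exo adduct and the lipase resolution; C2 from hydride attack anti to O1 and the chain; C3/C4 from epoxidation directed by the C2 hydroxyl; C8 from a Corey–Bakshi–Shibata reduction; C10 from a Shi epoxidation; the acyl stereocentre is bought as (R)-2-methylbutanoic acid.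

Key step: step 1

Remark 1: it is assumed that the lipase hydrolyses the (1R,2S,4R) antipode of racemic 3 faster, so that 4 is recovered as unreacted ester; this preference must be confirmed on the substrate.
Remark 2: 1, 2, 12, 17 and 25 are taken as commercial.

**Route**

Step 1
Reactants: 1 3-methylfuran; 2 methyl acrylate
Product: 3 racemic methyl 5-methyl-7-oxabicyclo[2.2.1]hept-5-ene-2-exo-carboxylate
Conditions: ZnI2 (0.3 equiv), neat in excess 2, 40 °C, sealed vessel, dark, 48 h; chromatography
Reagents that add atoms: none
Why: ZnI2 binds the acrylate carbonyl and lowers its LUMO so that 3-methylfuran reacts as the diene in a concerted suprafacial [4+2] cycloaddition; the closest known reaction type is the ZnI2-promoted Diels–Alder addition of furans to acrylates. Ring A (C1–C6) closes in this single pericyclic event through a six-membered transition state by formation of C1–C6 and C4–C5 at the furan 2,5-positions, and the furan oxygen becomes the C1–O–C4 bridge. C1 and C4 are fixed relative to each other by the suprafacial addition across the planar furan, and C6 relative to them by the exo or endo placement of the ester. Because the addition is reversible under these conditions, the more stable exo ester (CO2Me on the face of the oxygen bridge) should build up under thermodynamic control. The step also needs the para orientation (ester carbon bonded to the furan carbon remote from the methyl group), for which the only bias is the larger HOMO coefficient at the furan carbon next to the methyl group meeting the acrylate β-carbon; this bias is modest, so meta and endo isomers are to be removed by chromatography. The product is racemic and the absolute configuration is left to step 2.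

Step 2
Reactants: 3 racemic exo ester
Product: 4 methyl (1S,2R,4S)-5-methyl-7-oxabicyclo[2.2.1]hept-5-ene-2-carboxylate (2-exo ester)
Conditions: Candida rugosa lipase, KH2PO4/K2HPO4 buffer pH 7.2, t-BuOMe, 30 °C, stopped near half conversion; NaHCO3 extraction removes the acid
Reagents that add atoms: none
Why: Lipase-catalysed enantioselective ester hydrolysis (enzymatic kinetic resolution of a rigid bicyclic ester) should consume one antipode and leave the other, which fixes C1, C4 and C6 in the absolute sense without forming a new stereocentre.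

Step 3
Reactants: 4 resolved exo ester
Product: 6 methyl 6-exo-hydroxy-5-endo-methyl-7-oxabicyclo[2.2.1]heptane-2-exo-carboxylate, via alkylborane 5 (not isolated)
Conditions: BH3·THF, THF, 0 °C; then H2O2, aq. NaOAc, 0 °C to rt
Reagents that add atoms: borane–tetrahydrofuran, B.C1CCOC1 (boron of 5); hydrogen peroxide, OO (oxygen of 6)
Why: In this hydroboration–oxidation, borane adds syn from the exo face of the strained alkene with boron on the unsubstituted C2 and hydrogen on the methyl-bearing C3, so that oxidation with retention gives the 2-exo alcohol with the C3 methyl endo, while the ester is untouched at 0 °C and the buffered peroxide avoids saponification.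

Step 4
Reactants: 6 hydroxy ester
Product: 7 methyl 6-exo-(tert-butyldimethylsilyloxy)-5-endo-methyl-7-oxabicyclo[2.2.1]heptane-2-exo-carboxylate
Conditions: t-BuMe2SiOTf, 2,6-lutidine, CH2Cl2, −78 to 0 °C
Reagents that add atoms: tert-butyldimethylsilyl triflate, CC(C)(C)[Si](C)(C)OS(=O)(=O)C(F)(F)F
Why: Silylation of the secondary alcohol with a silyl triflate masks O2 for the organometallic and strongly basic steps that follow and changes no stereocentre.

Step 5
Reactants: 7 silyl ether ester
Product: 9 1-[6-exo-(tert-butyldimethylsilyloxy)-5-endo-methyl-7-oxabicyclo[2.2.1]hept-2-exo-yl]ethanone, via Weinreb amide 8 (not isolated)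
Conditions: MeNH(OMe)·HCl, i-PrMgCl, THF, −20 °C; then MeMgBr, −20 to 0 °C; aq. NH4Cl
Reagents that add atoms: N,O-dimethylhydroxylamine hydrochloride, CNOC.Cl (amide nitrogen group of 8); methylmagnesium bromide, C[Mg]Br (methyl group of 9)
Why: The chloromagnesium amide converts the ester into the N-methoxy-N-methylamide under conditions known to spare α-stereocentres, and MeMgBr then adds only once because the chelated tetrahedral intermediate survives until the quench (Weinreb ketone synthesis), so C6 is untouched.

Step 6
Reactants: 9 methyl ketone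
Product: 11 1-[6-exo-(tert-butyldimethylsilyloxy)-5-endo-methyl-7-oxabicyclo[2.2.1]hept-2-exo-yl]ethenyl trifluoromethanesulfonate, via potassium enolate 10 (not isolated)
Conditions: KN(SiMe3)2, THF, −78 °C; then PhNTf2, −78 to 0 °C
Reagents that add atoms: potassium bis(trimethylsilyl)amide, C[Si](C)(C)[N-][Si](C)(C)C.[K+] (potassium of 10); N-phenylbis(trifluoromethanesulfonimide), O=S(=O)(N(c1ccccc1)S(=O)(=O)C(F)(F)F)C(F)(F)F (triflyl group of 11)
Why: Kinetic deprotonation with the bulky amide occurs at the unhindered CH3 group and not at the tertiary C6–H, and O-sulfonylation of that enolate gives the 1,1-disubstituted alkenyl triflate (enol triflate formation) without epimerising C6.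

Step 7
Reactants: 12 4-methylpent-3-en-1-ol
Product: 13 4-methylpent-3-enal
Conditions: Dess–Martin periodinane, NaHCO3, CH2Cl2, 0 °C to rt; used at once as a solution
Reagents that add atoms: none
Why: Buffered Dess–Martin oxidation should give the β,γ-unsaturated aldehyde without moving the double bond into conjugation.

Step 8
Reactants: 11 alkenyl triflate; 13 4-methylpent-3-enal
Product: 14 2-[6-exo-(tert-butyldimethylsilyloxy)-5-endo-methyl-7-oxabicyclo[2.2.1]hept-2-exo-yl]-6-methylhepta-1,5-dien-3-ol (both C8 epimers)
Conditions: CrCl2 (4 equiv), NiCl2 (2 mol%), DMF, rt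
Reagents that add atoms: none
Why: In this Nozaki–Hiyama–Kishi coupling, zerovalent nickel inserts into the alkenyl C–O triflate bond, transmetallation gives an alkenylchromium species that adds chemoselectively to the aldehyde under non-basic conditions and forms C7–C8, with C8 expected as an epimer mixture that steps 9 and 10 correct.

Step 9
Reactants: 14 allylic alcohol (epimer mixture)
Product: 15 2-[6-exo-(tert-butyldimethylsilyloxy)-5-endo-methyl-7-oxabicyclo[2.2.1]hept-2-exo-yl]-6-methylhepta-1,5-dien-3-one
Conditions: Dess–Martin periodinane, NaHCO3, CH2Cl2, 0 °C; carried on without storage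
Reagents that add atoms: none
Why: Dess–Martin oxidation of the secondary allylic alcohol removes the uncontrolled C8 centre and gives the α-methylene ketone, and buffering at low temperature should keep the skipped C10=C11 bond out of conjugation.

Step 10
Reactants: 15 α-methylene ketone
Product: 16 (3S)-2-[6-exo-(tert-butyldimethylsilyloxy)-5-endo-methyl-7-oxabicyclo[2.2.1]hept-2-exo-yl]-6-methylhepta-1,5-dien-3-ol ((8S) alcohol)
Conditions: (R)-2-methyl-CBS-oxazaborolidine (0.2 equiv), catecholborane, toluene, −78 °C
Reagents that add atoms: none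
Why: In the Corey–Bakshi–Shibata reduction the (R)-oxazaborolidine should bind the ketone with the α-branched alkenyl group as the large and the C9 methylene as the small substituent and deliver hydride to the face that gives the (8S) alcohol, while catecholborane at −78 °C leaves the alkenes alone.

Step 11
Reactants: 16 (8S) alcohol; 17 angelic acid ((Z)-2-methylbut-2-enoic acid)
Product: 19 (8S) angelate of 16 (6-exo silyl ether retained), via mixed anhydride 18 (not isolated)
Conditions: 17, 2,4,6-trichlorobenzoyl chloride, Et3N, toluene, rt; then 16, 80 °C (no DMAP)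
Reagents that add atoms: 2,4,6-trichlorobenzoyl chloride, O=C(Cl)c1c(Cl)cc(Cl)cc1Cl (aroyl part of 18 only)
Why: In this DMAP-free Yamaguchi esterification the preformed mixed anhydride acylates the secondary alcohol at the less hindered angeloyl carbonyl, a protocol chosen because it avoids isomerisation of the (Z)-angelate to the tiglate, and C8 keeps its configuration.

Step 12
Reactants: 19 silyl ether angelate
Product: 20 (8S) angelate with free 6-exo hydroxyl on the bicycle (O2–H)
Conditions: HF·pyridine, pyridine, THF, 0 °C to rt
Reagents that add atoms: none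
Why: Fluoride-mediated desilylation under buffered acidic conditions frees O2 without forming an alkoxide that could take over the angeloyl group, and nothing in 19 is acid-labile at this stage.

Step 13
Reactants: 20 bicyclic alcohol
Product: 21 (8S) angelate with the 6-oxo-7-oxabicyclo[2.2.1]heptane core (C2 ketone)
Conditions: Dess–Martin periodinane, NaHCO3, CH2Cl2, rt
Reagents that add atoms: none
Why: Dess–Martin oxidation gives the C2 ketone under near-neutral conditions that tolerate the allylic ester and both alkenes, and the C3 centre next to the ketone is of no consequence because it becomes sp2 in step 14.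

Step 14
Reactants: 21 bicyclic ketone
Product: 24 (3S)-2-[(1S,6R)-6-hydroxy-4-methyl-5-oxocyclohex-3-en-1-yl]-6-methylhepta-1,5-dien-3-yl (Z)-2-methylbut-2-enoate (O1–H cis to the chain), via silyl enol ether 22 (not isolated), via silyl ether 23 (not isolated)
Conditions: Me3SiOTf, Et3N, CH2Cl2, 0 °C to rt; then 1 M HCl, THF, 0 °C
Reagents that add atoms: trimethylsilyl triflate, C[Si](C)(C)OS(=O)(=O)C(F)(F)F (silyl group of 22 and 23; none of its atoms remain in 24)
Why: Soft enolisation of the C2 ketone towards C3 (C1 is a bridgehead) gives the silyl enol ether, whose π-electrons expel the silyl-activated bridge oxygen from C4 (the β-elimination known for 7-oxanorbornan-2-ones under silyl triflate and amine), leaving the C3=C4 enone and O1 as a labile silyl ether that dilute acid cleaves; the C1–O bond is never broken, so O1 stays cis to the C6 chain.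

Step 15
Reactants: 24 hydroxy enone; 25 (R)-2-methylbutanoic acid
Product: 26 (R)-2-methylbutanoate of 24 at O1
Conditions: DCC, DMAP (0.1 equiv), CH2Cl2, 0 °C to rt
Reagents that add atoms: none
Why: Steglich esterification acylates the only free hydroxyl group, and the α-branched saturated acid is not prone to racemisation under these conditions, so the (R) acyl centre is carried over from 25.

Step 16
Reactants: 26 enone diester
Product: 27 cis allylic alcohol, (1R,2S,6S) on ring A (C2–OH cis to O1 and to the chain)
Conditions: NaBH4, CeCl3·7H2O, MeOH, −78 °C; cold aq. NH4Cl quench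
Reagents that add atoms: none
Why: The Luche reduction gives 1,2-reduction of the enone, and hydride should attack C2 from the face opposite the cis C1 acyloxy and C6 substituents (Felkin–Anh-type attack anti to the α-oxygen, the same sense as carvone to cis-carveol), which places the new hydroxyl cis to both.

Step 17
Reactants: 27 allylic alcohol
Product: 28 3,4-epoxide, (1R,2R,3R,4S,6S) on ring A (oxirane cis to the C2 hydroxyl)
Conditions: VO(acac)2 (5 mol%), t-BuOOH (decane solution), CH2Cl2, 0 °C to rt
Reagents that add atoms: tert-butyl hydroperoxide, CC(C)(C)OO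
Why: In this vanadium-catalysed hydroxyl-directed epoxidation the metal-bound C2 alkoxide delivers the peroxide oxygen to the adjacent C3=C4 bond on its own face, setting C3 and C4, while the undirected C7=C14 and C10=C11 alkenes should be left intact as in the epoxidation of carveol.

Step 18
Reactants: 28 ring epoxide
Product: 29 CNP0181486.1
Conditions: D-fructose-derived ketone of the Shi epoxidation (1,2:4,5-di-O-isopropylidene-β-D-erythro-2,3-hexodiulo-2,6-pyranose), KHSO5 (as Oxone, 2KHSO5·KHSO4·K2SO4), NaHCO3, MeCN/aq. Na2EDTA, pH 7–8, 0 °C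
Reagents that add atoms: potassium peroxymonosulfate, [K+].[O-]S(=O)(=O)OO
Why: In the Shi epoxidation the chiral dioxirane attacks the electron-rich trisubstituted C10=C11 alkene through a spiro transition state that should give the (R) oxirane carbon at C10, while the C7=C14 alkene (deactivated by the allylic ester) and the angelate are much less nucleophilic and the near-neutral buffer limits acyl shift from O1 to O2.

**Compound list**

1 | 3-methylfuran | Cc1ccoc1 | starting material
2 | methyl acrylate | C=CC(=O)OC | starting material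
3 | methyl 5-methyl-7-oxabicyclo[2.2.1]hept-5-ene-2-exo-carboxylate, racemate (the (1S,2R,4S) antipode is drawn) | COC(=O)[C@@H]1C[C@@H]2O[C@H]1C=C2C | intermediate
4 | methyl (1S,2R,4S)-5-methyl-7-oxabicyclo[2.2.1]hept-5-ene-2-carboxylate (2-exo, single enantiomer) | COC(=O)[C@@H]1C[C@@H]2O[C@H]1C=C2C | intermediate
5 | methyl 6-exo-boranyl-5-endo-methyl-7-oxabicyclo[2.2.1]heptane-2-exo-carboxylate (alkylborane, not isolated) | COC(=O)[C@@H]1C[C@@H]2O[C@H]1[C@@H](B)[C@@H]2C | intermediate
6 | methyl 6-exo-hydroxy-5-endo-methyl-7-oxabicyclo[2.2.1]heptane-2-exo-carboxylate (absolute series of 4) | COC(=O)[C@@H]1C[C@@H]2O[C@H]1[C@@H](O)[C@@H]2C | intermediate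
7 | methyl 6-exo-(tert-butyldimethylsilyloxy)-5-endo-methyl-7-oxabicyclo[2.2.1]heptane-2-exo-carboxylate | COC(=O)[C@@H]1C[C@@H]2O[C@H]1[C@@H](O[Si](C)(C)C(C)(C)C)[C@@H]2C | intermediate
8 | N-methoxy-N-methyl amide corresponding to ester 7 (Weinreb amide, not isolated) | CON(C)C(=O)[C@@H]1C[C@@H]2O[C@H]1[C@@H](O[Si](C)(C)C(C)(C)C)[C@@H]2C | intermediate
9 | 1-[6-exo-(tert-butyldimethylsilyloxy)-5-endo-methyl-7-oxabicyclo[2.2.1]hept-2-exo-yl]ethanone | CC(=O)[C@@H]1C[C@@H]2O[C@H]1[C@@H](O[Si](C)(C)C(C)(C)C)[C@@H]2C | intermediate
10 | potassium enolate of 9 on the methyl side (not isolated) | C=C([O-])[C@@H]1C[C@@H]2O[C@H]1[C@@H](O[Si](C)(C)C(C)(C)C)[C@@H]2C.[K+] | intermediate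
11 | 1-[6-exo-(tert-butyldimethylsilyloxy)-5-endo-methyl-7-oxabicyclo[2.2.1]hept-2-exo-yl]ethenyl trifluoromethanesulfonate | C=C(OS(=O)(=O)C(F)(F)F)[C@@H]1C[C@@H]2O[C@H]1[C@@H](O[Si](C)(C)C(C)(C)C)[C@@H]2C | intermediate
12 | 4-methylpent-3-en-1-ol | CC(C)=CCCO | starting material
13 | 4-methylpent-3-enal | CC(C)=CCC=O | intermediate
14 | 2-[6-exo-(tert-butyldimethylsilyloxy)-5-endo-methyl-7-oxabicyclo[2.2.1]hept-2-exo-yl]-6-methylhepta-1,5-dien-3-ol, both C8 epimers (C8 left undefined) | C=C(C(O)CC=C(C)C)[C@@H]1C[C@@H]2O[C@H]1[C@@H](O[Si](C)(C)C(C)(C)C)[C@@H]2C | intermediate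
15 | 2-[6-exo-(tert-butyldimethylsilyloxy)-5-endo-methyl-7-oxabicyclo[2.2.1]hept-2-exo-yl]-6-methylhepta-1,5-dien-3-one | C=C(C(=O)CC=C(C)C)[C@@H]1C[C@@H]2O[C@H]1[C@@H](O[Si](C)(C)C(C)(C)C)[C@@H]2C | intermediate
16 | (3S)-2-[6-exo-(tert-butyldimethylsilyloxy)-5-endo-methyl-7-oxabicyclo[2.2.1]hept-2-exo-yl]-6-methylhepta-1,5-dien-3-ol ((8S) alcohol) | C=C([C@H](CC=C(C)C)O)[C@@H]1C[C@@H]2O[C@H]1[C@@H](O[Si](C)(C)C(C)(C)C)[C@@H]2C | intermediate
17 | angelic acid, (Z)-2-methylbut-2-enoic acid | C/C=C(/C)C(=O)O | starting material
18 | angelic 2,4,6-trichlorobenzoic anhydride (not isolated) | C/C=C(/C)C(=O)OC(=O)c1c(Cl)cc(Cl)cc1Cl | intermediate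
19 | (8S) angelate of 16, 6-exo silyl ether retained | C=C([C@H](CC=C(C)C)OC(=O)/C(C)=C\C)[C@@H]1C[C@@H]2O[C@H]1[C@@H](O[Si](C)(C)C(C)(C)C)[C@@H]2C | intermediate
20 | (8S) angelate with free 6-exo hydroxyl on the bicycle | C=C([C@H](CC=C(C)C)OC(=O)/C(C)=C\C)[C@@H]1C[C@@H]2O[C@H]1[C@@H](O)[C@@H]2C | intermediate
21 | (8S) angelate with 5-endo-methyl-6-oxo-7-oxabicyclo[2.2.1]heptane core | C=C([C@H](CC=C(C)C)OC(=O)/C(C)=C\C)[C@@H]1C[C@@H]2O[C@H]1C(=O)[C@@H]2C | intermediate
22 | trimethylsilyl enol ether of 21 (C2=C3, not isolated) | C=C([C@H](CC=C(C)C)OC(=O)/C(C)=C\C)[C@@H]1C[C@@H]2O[C@H]1C(O[Si](C)(C)C)=C2C | intermediate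
23 | O1-trimethylsilyl ether of 24 (not isolated) | C=C([C@H](CC=C(C)C)OC(=O)/C(C)=C\C)[C@@H]1CC=C(C)C(=O)[C@@H]1O[Si](C)(C)C | intermediate
24 | (3S)-2-[(1S,6R)-6-hydroxy-4-methyl-5-oxocyclohex-3-en-1-yl]-6-methylhepta-1,5-dien-3-yl (Z)-2-methylbut-2-enoate | C=C([C@H](CC=C(C)C)OC(=O)/C(C)=C\C)[C@@H]1CC=C(C)C(=O)[C@@H]1O | intermediate
25 | (R)-2-methylbutanoic acid | CC[C@@H](C)C(=O)O | starting material
26 | O1-(R)-2-methylbutanoate of 24 (enone diester) | C=C([C@H](CC=C(C)C)OC(=O)/C(C)=C\C)[C@@H]1CC=C(C)C(=O)[C@@H]1OC(=O)[C@H](C)CC | intermediate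
27 | allylic alcohol from 26, ring A (1R,2S,6S), C2–OH cis to O1 and chain | C=C([C@H](CC=C(C)C)OC(=O)/C(C)=C\C)[C@@H]1CC=C(C)[C@H](O)[C@@H]1OC(=O)[C@H](C)CC | intermediate
28 | 3,4-epoxide of 27, ring A (1R,2R,3R,4S,6S), C10=C11 alkene still present | C=C([C@H](CC=C(C)C)OC(=O)/C(C)=C\C)[C@@H]1C[C@@H]2O[C@]2(C)[C@H](O)[C@@H]1OC(=O)[C@H](C)CC | intermediate
29 | CNP0181486.1: ring A (1R,2R,3R,4S,6S) 3,4-epoxy-2-hydroxy-3-methylcyclohexyl (2R)-2-methylbutanoate bearing at C6 the (3S)-3-angeloyloxy-4-[(2R)-3,3-dimethyloxiran-2-yl]but-1-en-2-yl chain | C=C([C@H](C[C@H]1OC1(C)C)OC(=O)/C(C)=C\C)[C@@H]1C[C@@H]2O[C@]2(C)[C@H](O)[C@@H]1OC(=O)[C@H](C)CC | target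

**Step count**

Total: 18 steps. Longest linear sequence: 17 steps (steps 1–6 and 8–18); step 7 is a one-step side branch. The cycloaddition in step 1 is expected to cost material through isomer separation, not to fail outright.

**Steps most likely to fail**

Step 2. The enzyme may discriminate poorly between the two antipodes of this compact bicycle, or may hydrolyse the wanted antipode. The fallback replaces the kinetic resolution by separation of covalent diastereomers and sets out from 3. Saponification (LiOH, THF/H2O, 0 °C, then HCl) gives racemic 5-methyl-7-oxabicyclo[2.2.1]hept-5-ene-2-exo-carboxylic acid F1. Coupling with (S)-4-benzyloxazolidin-2-one (DCC, DMAP cat., CH2Cl2) gives two imides: the one with the (1S,2R,4S) bicycle, F2, and the one with the (1R,2S,4R) bicycle, F3. These should separate by chromatography or crystallisation and are to be assigned crystallographically. Exocyclic methanolysis of F2 with MgBr(OMe) (from MeMgBr in MeOH, 0 °C) releases the auxiliary and returns to the route at 4. The same path serves if the enzyme prefers the wrong antipode.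

Step 14. Ionisation of the allylic angelate or silylation of the angelate by the silyl triflate may compete with enolisation and bridge cleavage, and the freed α-ketol may epimerise at C1 during hydrolysis. The fallback is an anionic fragmentation with in-flask acylation; it sets out from 21 and bypasses 22–24. (R)-2-Methylbutanoic anhydride F4 is made beforehand from 25 (DCC, 0.5 equiv, CH2Cl2). LiN(SiMe3)2 (1.05 equiv, THF, −78 °C) converts 21 into its lithium enolate F5. On warming to −20 °C this should expel the bridge oxygen from C4 by an E1cB pathway and give the lithium alkoxide of 24, F6. Addition of F4 traps F6 at O1, and the fallback comes back to the route at 26.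

Step 18. A base-promoted acyl shift from O1 to the free C2 hydroxyl and slow oxidation of that carbinol may compete with epoxidation, and an error at C10 cannot be corrected on the final compound. The fallback moves the chain epoxidation ahead of the creation of the C2 hydroxyl and sets out from 26, whose C3=C4 bond is electron-poor and inert to the dioxirane. Shi epoxidation under the conditions of step 18 gives the (10R) epoxy enone diester F7. Luche reduction (NaBH4, CeCl3·7H2O, MeOH, −78 °C) gives the cis allylic alcohol F8. VO(acac)2/t-BuOOH epoxidation directed by the C2 hydroxyl then closes the ring oxirane, and the fallback arrives at 29.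

**Further compounds**

F1 | step 2 | racemic 5-methyl-7-oxabicyclo[2.2.1]hept-5-ene-2-exo-carboxylic acid (the (1S,2R,4S) antipode is drawn) | OC(=O)[C@@H]1C[C@@H]2O[C@H]1C=C2C
F2 | step 2 | (S)-4-benzyl-3-[(1S,2R,4S)-5-methyl-7-oxabicyclo[2.2.1]hept-5-ene-2-exo-carbonyl]oxazolidin-2-one | O=C([C@@H]1C[C@@H]2O[C@H]1C=C2C)N1[C@@H](Cc2ccccc2)COC1=O
F3 | step 2 | (S)-4-benzyl-3-[(1R,2S,4R)-5-methyl-7-oxabicyclo[2.2.1]hept-5-ene-2-exo-carbonyl]oxazolidin-2-one | O=C([C@H]1C[C@H]2O[C@@H]1C=C2C)N1[C@@H](Cc2ccccc2)COC1=O
F4 | step 14 | (R)-2-methylbutanoic anhydride | CC[C@@H](C)C(=O)OC(=O)[C@H](C)CC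
F5 | step 14 | lithium enolate of 21 (C2=C3) | C=C([C@H](CC=C(C)C)OC(=O)/C(C)=C\C)[C@@H]1C[C@@H]2O[C@H]1C([O-])=C2C.[Li+]
F6 | step 14 | lithium alkoxide of 24 | C=C([C@H](CC=C(C)C)OC(=O)/C(C)=C\C)[C@@H]1CC=C(C)C(=O)[C@@H]1[O-].[Li+]
F7 | step 18 | (10R)-10,11-epoxide of enone diester 26 | C=C([C@H](C[C@H]1OC1(C)C)OC(=O)/C(C)=C\C)[C@@H]1CC=C(C)C(=O)[C@@H]1OC(=O)[C@H](C)CC
F8 | step 18 | (10R)-10,11-epoxide of allylic alcohol 27 | C=C([C@H](C[C@H]1OC1(C)C)OC(=O)/C(C)=C\C)[C@@H]1CC=C(C)[C@H](O)[C@@H]1OC(=O)[C@H](C)CC
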